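**Assumptions**
- The target is drawn as the free bis(hydrogen sulfate). It is made as the disodium salt and protonated on an H⁺ resin.
- The sense of induction of the phosphoramidite ligand in Steps 5 and 12 is assigned by analogy with cyclohexenone additions. If it is opposite, the other ligand enantiomer is used.
- Locants in the "Why" lines refer to the product name of that step. The route is a proposal; stereochemical outcomes are predictions from conformational models.

## Retrosynthetic overview
1. Target ⇐ hydroquinone ⇐ quinone ⇐ dimethyl ether 29 (sulfation and arene unmasking last).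
2. 29 ⇐ West allylic o-DPPB ester 13 + East Grignard from iodide 28, by Cu-mediated syn-SN2′; this forms the C–C link, the West quaternary carbon and the West ring alkene in one step.
3. West: Robinson annulation (intramolecular aldol) gives ring B, oxidised to a prochiral dienone; two conjugate additions set three contiguous centres; a second intramolecular aldol condensation closes ring A.
4. East: the gem-dimethyl ring is bought; asymmetric conjugate addition sets the ring-fusion CH; intramolecular aldol condensation closes the second ring; Johnson–Claisen sets the quaternary carbon and the ring alkene; methylenation/hydrogenation sets the secondary methyl.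
5. Ring order: West B → West A; East second ring onto the purchased ring; the two decalins are joined last.

## West fragment

**Step 1**
Reactants: 1, 2-bromo-1,4-dimethoxybenzene; 2, 2-methylprop-2-en-1-ol
Product: 3, 3-(2,5-dimethoxyphenyl)-2-methylpropanal (racemic)
Conditions: Pd(OAc)2 (2 mol%), Bu4NCl, NaHCO3, DMF, 100 °C
Reagents that add atoms: 2-methylprop-2-en-1-ol (2), C=C(C)CO
Why: Heck arylation of the allylic alcohol followed by β-hydride elimination towards the carbinol gives the aldehyde directly; no stereocontrol is needed because the centre is erased in Step 4.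

**Step 2**
Reactants: 3; 4, but-3-en-2-one
Product: 5, 4-[(2,5-dimethoxyphenyl)methyl]-4-methylcyclohex-2-en-1-one (racemic)
Conditions: KOH (0.2 equiv), EtOH, 0 °C → reflux
Reagents that add atoms: but-3-en-2-one (4), CC(=O)C=C
Why: Robinson annulation: Michael addition of the α-branched aldehyde, then the methyl ketone closes the ring by intramolecular aldol condensation onto the aldehyde.

**Step 3**
Reactants: 5
Product: 6, {4-[(2,5-dimethoxyphenyl)methyl]-4-methylcyclohexa-1,5-dien-1-yl}oxy(trimethyl)silane (racemic)
Conditions: LDA, THF, −78 °C; TMSCl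
Reagents that add atoms: chlorotrimethylsilane, C[Si](C)(C)Cl
Why: Kinetic α′-deprotonation of the enone gives the cross-conjugated silyl dienol ether regioselectively.

**Step 4**
Reactants: 6
Product: 7, 4-[(2,5-dimethoxyphenyl)methyl]-4-methylcyclohexa-2,5-dien-1-one (achiral, prochiral)
Conditions: Pd(OAc)2 (1.05 equiv), MeCN, rt
Reagents that add atoms: none
Why: Saegusa–Ito oxidation gives the cross-conjugated dienone under neutral conditions that leave the electron-rich benzylic CH2 alone.

**Step 5**
Reactants: 7; 8, 2-(3-chloropropyl)-2-methyl-1,3-dioxolane (used as its diorganozinc)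
Product: 9, (4S,5R)-4-[(2,5-dimethoxyphenyl)methyl]-4-methyl-5-[3-(2-methyl-1,3-dioxolan-2-yl)propyl]cyclohex-2-en-1-one
Conditions: 8, Mg, THF; ZnCl2 (0.5 equiv), dioxane (R2Zn); Cu(OTf)2 (2 mol%), (S,R,R)-Feringa phosphoramidite (4 mol%), toluene, −30 °C
Reagents that add atoms: 2-(3-chloropropyl)-2-methyl-1,3-dioxolane (8), CC1(CCCCl)OCCO1
Why: Cu-catalysed asymmetric conjugate addition desymmetrises the dienone; the ligand chooses one enantiotopic alkene and the alkyl group enters anti to the larger benzyl group, setting C4 and C5 together.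

**Step 6**
Reactants: 9
Product: 10, (3R,4R,5R)-4-[(2,5-dimethoxyphenyl)methyl]-3,4-dimethyl-5-[3-(2-methyl-1,3-dioxolan-2-yl)propyl]cyclohexan-1-one
Conditions: Me2CuLi (2 equiv), TMSCl, THF, −78 → 0 °C; then K2CO3, MeOH
Reagents that add atoms: lithium dimethylcuprate, [Li+].C[Cu-]C
Why: Cuprate conjugate addition by axial attack trans to the C5 side chain (3,5-trans rule) and anti to the pseudoaxial C4 methyl, which places the new methyl cis to the benzyl group.

**Step 7**
Reactants: 10
Product: 11, (3R,4R,4aS)-4-[(2,5-dimethoxyphenyl)methyl]-3,4,8-trimethyl-3,4,4a,5,6,7-hexahydronaphthalen-1(2H)-one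
Conditions: 2 M HCl, THF, rt; then KOH, MeOH, reflux
Reagents that add atoms: none
Why: Ketal hydrolysis then intramolecular aldol condensation; only attack of the ring α-carbon on the side-chain ketone gives a fused six-membered ring that can dehydrate, and no stereocentre is epimerisable.

**Step 8**
Reactants: 11
Product: 12, (1S,3R,4R,4aS)-4-[(2,5-dimethoxyphenyl)methyl]-3,4,8-trimethyl-1,2,3,4,4a,5,6,7-octahydronaphthalen-1-ol
Conditions: L-Selectride, THF, −78 °C
Reagents that add atoms: none
Why: 1,2-reduction of the tetrasubstituted enone; the axial C3 methyl blocks axial attack, so hydride comes from the opposite face and gives the axial (1S) alcohol, cis to H-4a.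

**Step 9**
Reactants: 12
Product: 13, the 2-(diphenylphosphanyl)benzoate of 12 (same stereocentres)
Conditions: 2-(Ph2P)C6H4CO2H, DCC, DMAP, CH2Cl2, rt
Reagents that add atoms: 2-(diphenylphosphanyl)benzoic acid, OC(=O)c1ccccc1P(c1ccccc1)c1ccccc1
Why: Steglich esterification installs the phosphine-bearing leaving group that directs copper in Step 22.

## East fragment

**Step 10**
Reactants: 14, 3-chloropropanoyl chloride; 15, isopropenylmagnesium bromide
Product: 16, 5-chloro-2-methylpent-1-en-3-one
Conditions: 15, ZnCl2, THF, 0 °C; then 14, Pd(PPh3)4 (2 mol%), 0 °C → rt; used crude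
Reagents that add atoms: isopropenylmagnesium bromide (15), C=C(C)[Mg]Br
Why: Negishi acylation of the alkenylzinc gives the ketone without over-addition or conjugate addition to the product enone.

**Step 11**
Reactants: 16
Product: 17, 2-(2-chloroethyl)-2-(prop-1-en-2-yl)-1,3-dioxolane
Conditions: TMSOCH2CH2OTMS, TMSOTf (cat.), CH2Cl2, −78 → −20 °C
Reagents that add atoms: 1,2-bis(trimethylsilyloxy)ethane, C[Si](C)(C)OCCO[Si](C)(C)C
Why: Noyori ketalisation protects the enone carbonyl without conjugate addition of the diol or alkene migration.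

**Step 12**
Reactants: 17 (as its diorganozinc); 18, 4,4-dimethylcyclohex-2-en-1-one
Product: 19, (3S)-4,4-dimethyl-3-{2-[2-(prop-1-en-2-yl)-1,3-dioxolan-2-yl]ethyl}cyclohexan-1-one
Conditions: 17, Mg, THF; ZnCl2 (0.5 equiv), dioxane; Cu(OTf)2 (2 mol%), (R,S,S)-Feringa phosphoramidite (4 mol%), toluene, −30 °C
Reagents that add atoms: 2-(2-chloroethyl)-2-(prop-1-en-2-yl)-1,3-dioxolane (17), ClCCC1(OCCO1)C(C)=C
Why: Feringa-type asymmetric conjugate addition, for which this enone is a standard substrate, sets the future ring-fusion CH under ligand control.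

**Step 13**
Reactants: 19
Product: 20, (3S)-3-[2-(2-acetyl-1,3-dioxolan-2-yl)ethyl]-4,4-dimethylcyclohexan-1-one
Conditions: O3, CH2Cl2/MeOH, −78 °C; Me2S
Reagents that add atoms: ozone, [O-][O+]=O
Why: Ozonolysis of the only alkene unmasks the methyl ketone while the neighbouring carbonyl stays protected.

**Step 14**
Reactants: 20
Product: 21, (4aR)-7,7-(ethylenedioxy)-4,4,8-trimethyl-3,4,4a,5,6,7-hexahydronaphthalen-1(2H)-one
Conditions: KOH, MeOH, reflux
Reagents that add atoms: none
Why: Intramolecular aldol condensation; the acetyl group can enolise only towards its methyl (eight-membered ring, not formed), so only the ring C2 enolate attacks the acetyl carbonyl to give the fused six-membered enone.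

**Step 15**
Reactants: 21
Product: 22, (1S,4aR)-7,7-(ethylenedioxy)-4,4,8-trimethyl-1,2,3,4,4a,5,6,7-octahydronaphthalen-1-ol
Conditions: NaBH4, CeCl3·7H2O, MeOH, −20 °C
Reagents that add atoms: none
Why: Luche 1,2-reduction; the small hydride attacks axially on the face of the axial H-4a, giving the equatorial (1S) alcohol trans to H-4a.

**Step 16**
Reactants: 22
Product: 23, ethyl [(1S,4aR)-2,2-(ethylenedioxy)-1,5,5-trimethyl-1,2,3,4,4a,5,6,7-octahydronaphthalen-1-yl]acetate
Conditions: MeC(OEt)3 (solvent), EtCO2H (cat.), 140 °C, EtOH distilled off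
Reagents that add atoms: triethyl orthoacetate, CC(OCC)(OCC)OCC
Why: Johnson–Claisen rearrangement; the suprafacial [3,3] shift transfers the C–O configuration to the new quaternary carbon (acetate arm trans to H-4a) and moves the alkene to its final position.

**Step 17**
Reactants: 23
Product: 24, ethyl [(1S,4aR)-1,5,5-trimethyl-2-oxo-1,2,3,4,4a,5,6,7-octahydronaphthalen-1-yl]acetate
Conditions: 2 M HCl, THF, 45 °C
Reagents that add atoms: water, O
Why: Ketal hydrolysis; the quaternary α-carbon prevents conjugation or epimerisation of the β,γ-unsaturated ketone.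

**Step 18**
Reactants: 24
Product: 25, ethyl [(1R,4aR)-1,5,5-trimethyl-2-methylidene-1,2,3,4,4a,5,6,7-octahydronaphthalen-1-yl]acetate
Conditions: Ph3PCH3Br, KHMDS, THF, 0 → 65 °C
Reagents that add atoms: methylidenetriphenylphosphorane, C=P(c1ccccc1)(c1ccccc1)c1ccccc1
Why: Wittig methylenation of the ketone; the ester does not react with the non-stabilised ylide under these conditions.

**Step 19**
Reactants: 25
Product: 26, ethyl [(1R,2S,4aR)-1,2,5,5-tetramethyl-1,2,3,4,4a,5,6,7-octahydronaphthalen-1-yl]acetate
Conditions: H2 (1 atm), PtO2, EtOAc, rt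
Reagents that add atoms: none
Why: Hydrogenation of the 1,1-disubstituted alkene only (the ring alkene is trisubstituted and flanked by a quaternary carbon); H2 adds anti to the axial C1 methyl, giving the cis-1,2-dimethyl arrangement.

**Step 20**
Reactants: 26
Product: 27, 2-[(1R,2S,4aR)-1,2,5,5-tetramethyl-1,2,3,4,4a,5,6,7-octahydronaphthalen-1-yl]ethan-1-ol
Conditions: LiAlH4, THF, 0 °C
Reagents that add atoms: none
Why: Ester reduction to the primary alcohol.

**Step 21**
Reactants: 27
Product: 28, (1R,2S,4aR)-1-(2-iodoethyl)-1,2,5,5-tetramethyl-1,2,3,4,4a,5,6,7-octahydronaphthalene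
Conditions: I2, PPh3, imidazole, CH2Cl2, 0 °C → rt
Reagents that add atoms: iodine, II
Why: Appel iodination of an unhindered primary alcohol.

## Fragment union and endgame

**Step 22**
Reactants: 13; 28
Product: 29, 2-{[(1R,2R,5S,8aS)-1,2,5-trimethyl-5-{2-[(1R,2S,4aR)-1,2,5,5-tetramethyl-1,2,3,4,4a,5,6,7-octahydronaphthalen-1-yl]ethyl}-1,2,3,5,6,7,8,8a-octahydronaphthalen-1-yl]methyl}-1,4-dimethoxybenzene
Conditions: 28 (1.3 equiv), t-BuLi (2.1 equiv), Et2O, −78 °C; MgBr2·OEt2; added slowly to 13, CuBr·SMe2 (0.5 equiv), Et2O, rt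
Reagents that add atoms: iodide 28, ICC[C@@]1(C)C2=CCCC(C)(C)[C@H]2CC[C@@H]1C
Why: o-DPPB-directed Cu-mediated syn-SN2′ allylic substitution; the phosphine delivers the alkyl group to the alkene terminus on the face of the axial C–O bond, creating the (5S) quaternary carbon and the trisubstituted ring alkene.

**Step 23**
Reactants: 29
Product: 30, the corresponding 2-substituted cyclohexa-2,5-diene-1,4-dione (quinone), same seven stereocentres
Conditions: CAN (2.5 equiv), MeCN/H2O, 0 °C
Reagents that add atoms: water, O
Why: CAN oxidative demethylation of the 1,4-dimethoxyarene to the quinone, as used for avarol-type dimethyl ethers; isolated trisubstituted alkenes survive.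

**Step 24**
Reactants: 30
Product: 31, the corresponding 2-substituted benzene-1,4-diol (hydroquinone)
Conditions: Na2S2O4, EtOAc/H2O, rt, under Ar; used directly
Reagents that add atoms: none
Why: Dithionite reduction of the quinone to the air-sensitive hydroquinone.

**Step 25**
Reactants: 31
Product: 32, target
Conditions: SO3·pyridine (8 equiv), pyridine, 60 °C; aq. Na2CO3 (disodium salt); Dowex 50W (H⁺), 0 °C
Reagents that add atoms: sulfur trioxide–pyridine complex, [O-]S(=O)(=O)[n+]1ccccc1
Why: O-sulfation of both phenols with SO3·pyridine; no stereocentre is touched.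

## Compound list
1 | 2-bromo-1,4-dimethoxybenzene | COc1ccc(OC)c(Br)c1 | starting material
2 | 2-methylprop-2-en-1-ol | C=C(C)CO | starting material
3 | 3-(2,5-dimethoxyphenyl)-2-methylpropanal (rac) | O=CC(C)Cc1cc(OC)ccc1OC | intermediate
4 | but-3-en-2-one | CC(=O)C=C | starting material
5 | 4-[(2,5-dimethoxyphenyl)methyl]-4-methylcyclohex-2-en-1-one (rac) | O=C1C=CC(C)(Cc2cc(OC)ccc2OC)CC1 | intermediate
6 | silyl dienol ether of 5 (rac) | C[Si](C)(C)OC1=CCC(C)(Cc2cc(OC)ccc2OC)C=C1 | intermediate
7 | 4-[(2,5-dimethoxyphenyl)methyl]-4-methylcyclohexa-2,5-dien-1-one | O=C1C=CC(C)(Cc2cc(OC)ccc2OC)C=C1 | intermediate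
8 | 2-(3-chloropropyl)-2-methyl-1,3-dioxolane | CC1(CCCCl)OCCO1 | starting material
9 | (4S,5R)-cyclohexenone | O=C1C=C[C@@](C)(Cc2cc(OC)ccc2OC)[C@H](CCCC2(C)OCCO2)C1 | intermediate
10 | (3R,4R,5R)-cyclohexanone | C[C@@H]1CC(=O)C[C@@H](CCCC2(C)OCCO2)[C@]1(C)Cc1cc(OC)ccc1OC | intermediate
11 | (3R,4R,4aS)-bicyclic enone | C[C@@H]1CC(=O)C2=C(C)CCC[C@H]2[C@]1(C)Cc1cc(OC)ccc1OC | intermediate
12 | (1S,3R,4R,4aS)-allylic alcohol | C[C@@H]1C[C@H](O)C2=C(C)CCC[C@H]2[C@]1(C)Cc1cc(OC)ccc1OC | intermediate
13 | o-DPPB ester of 12 | C[C@@H]1C[C@H](OC(=O)c3ccccc3P(c3ccccc3)c3ccccc3)C2=C(C)CCC[C@H]2[C@]1(C)Cc1cc(OC)ccc1OC | intermediate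
14 | 3-chloropropanoyl chloride | ClCCC(Cl)=O | starting material
15 | isopropenylmagnesium bromide | C=C(C)[Mg]Br | starting material
16 | 5-chloro-2-methylpent-1-en-3-one | ClCCC(=O)C(C)=C | intermediate
17 | 2-(2-chloroethyl)-2-(prop-1-en-2-yl)-1,3-dioxolane | ClCCC1(OCCO1)C(C)=C | intermediate
18 | 4,4-dimethylcyclohex-2-en-1-one | O=C1C=CC(C)(C)CC1 | starting material
19 | (3S)-conjugate adduct | O=C1CCC(C)(C)[C@@H](CCC2(OCCO2)C(C)=C)C1 | intermediate
20 | (3S)-diketone mono-ketal | O=C1CCC(C)(C)[C@@H](CCC2(OCCO2)C(C)=O)C1 | intermediate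
21 | (4aR)-bicyclic enone ketal | O=C1CCC(C)(C)[C@H]2CCC3(OCCO3)C(C)=C12 | intermediate
22 | (1S,4aR)-allylic alcohol | O[C@H]1CCC(C)(C)[C@H]2CCC3(OCCO3)C(C)=C12 | intermediate
23 | (1S,4aR)-Claisen ester ketal | CCOC(=O)C[C@@]1(C)C2=CCCC(C)(C)[C@H]2CCC13OCCO3 | intermediate
24 | (1S,4aR)-keto ester | CCOC(=O)C[C@@]1(C)C2=CCCC(C)(C)[C@H]2CCC1=O | intermediate
25 | (1R,4aR)-methylidene ester | CCOC(=O)C[C@@]1(C)C2=CCCC(C)(C)[C@H]2CCC1=C | intermediate
26 | (1R,2S,4aR)-ester | CCOC(=O)C[C@@]1(C)C2=CCCC(C)(C)[C@H]2CC[C@@H]1C | intermediate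
27 | (1R,2S,4aR)-alcohol | OCC[C@@]1(C)C2=CCCC(C)(C)[C@H]2CC[C@@H]1C | intermediate
28 | (1R,2S,4aR)-iodide | ICC[C@@]1(C)C2=CCCC(C)(C)[C@H]2CC[C@@H]1C | intermediate
29 | hydroquinone dimethyl ether | C[C@@H]1CC=C2[C@@H](CCC[C@@]2(C)CC[C@@]2(C)C3=CCCC(C)(C)[C@H]3CC[C@@H]2C)[C@]1(C)Cc1cc(OC)ccc1OC | intermediate
30 | quinone | C[C@@H]1CC=C2[C@@H](CCC[C@@]2(C)CC[C@@]2(C)C3=CCCC(C)(C)[C@H]3CC[C@@H]2C)[C@]1(C)CC1=CC(=O)C=CC1=O | intermediate
31 | hydroquinone | C[C@@H]1CC=C2[C@@H](CCC[C@@]2(C)CC[C@@]2(C)C3=CCCC(C)(C)[C@H]3CC[C@@H]2C)[C@]1(C)Cc1cc(O)ccc1O | intermediate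
32 | target | C[C@@H]1CC=C2[C@@H](CCC[C@@]2(C)CC[C@@]2(C)C3=CCCC(C)(C)[C@H]3CC[C@@H]2C)[C@]1(C)Cc1cc(OS(=O)(=O)O)ccc1OS(=O)(=O)O | target

## Step count
- Total steps: 25.
- Longest linear sequence: 16 (Steps 10–25, from 14/15 to 32), which is 64% of the total. The West branch is 9 steps before the union.

## Three steps most likely to fail, with fallbacks
1. **Step 22 (directed SN2′ union).** The alkene is tetrasubstituted, the new centre is quaternary, and the nucleophile is a valuable β-quaternary Grignard; SN2 attack or ester cleavage could compete. Fallback: give each fragment a one-carbon handle by Still [2,3]-Wittig rearrangement of allylic alcohols 12 and 22 (Bu3SnCH2I, then n-BuLi), which sets the same quaternary centres and alkenes. Then join a West neopentyl aldehyde and an East PT-sulfone by Julia–Kocienski olefination and reduce the new disubstituted alkene with diimide.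
2. **Step 5 (desymmetrising conjugate addition).** Facial discrimination between benzyl and methyl on the dienone may be modest, and the ee is untested for this substrate. Fallback: set the methyl-bearing and quaternary centres first by Cu-catalysed asymmetric addition of Me3Al to 2-(2,5-dimethoxybenzyl)cyclohex-2-enone with MeI trapping of the enolate. Convert that ketone to the cyclohexene (enol triflate, Pd/HCO2H), oxidise the allylic CH2 to the 4,4,5-trisubstituted cyclohexenone, and add the side chain by substrate-controlled cuprate addition trans to the ring methyl.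
3. **Step 16 (Johnson–Claisen).** The new quaternary carbon sits next to a ketal carbon, and the required alcohol is equatorial, so the ring must twist to reach the transition state; elimination to a diene may compete. Fallback: reduce 21 with L-Selectride to the axial (1R) alcohol, make its phosphate, and install the two-carbon arm by Cu-mediated anti-SN2′ substitution with vinylmagnesium bromide. Hydroborate the vinyl group (9-BBN) to the primary alcohol after the methylenation/hydrogenation sequence.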